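**Retrosynthetic overview**
- The strategy rests on ring B (C1' bridge carbon, C2' OH, C3' butanoyl, C4' OH, C5' methyl, C6' OMe): it is hexasubstituted with oxygen and carbon substituents alternating, and only the oxygen at C6', between C1' and C5', is methylated.
- The target comes from hydrogenolysis of four benzyl ethers; the C3' butanoyl group is added last at the only free ring B carbon by ortho-formylation, propyl Grignard addition and oxidation.
- Ring B is built by benzannulation of a ring A-substituted methoxyalkyne with 3-(benzyloxy)-2-methylcyclobutenone. The bonds C1'–C2' and C5'–C6' form in a [2+2] step and C2'–C3' closes the ring, so the three oxygens arrive as free OH, OMe and O-benzyl.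
- The methoxyalkyne comes from a ring A benzylic bromide and methoxyethynylzinc chloride (Negishi coupling). The bromide comes from 2-methylphloroglucinol by acylation, formylation, benzylation, reduction and bromination. The cyclobutenone comes from ketene and 1-(benzyloxy)propyne.
- Ring order: ring A (C1 pentanoyl, C2/C4/C6 oxygens, C3 methyl, C5 bridge) is bought and only substituted; ring B is the one ring formed, in the key step.

Key step: step 10

Remark: the target has no stereocenter; the two stereocenters that appear on the way (in 23 and 28) are racemic and are destroyed again.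

**Route**

Step 1
Reactants: 1 2-methylphloroglucinol; 2 pentanoyl chloride
Product: 3 1-(2,4,6-trihydroxy-3-methylphenyl)pentan-1-one
Conditions: AlCl3 (3 equiv), PhNO2/CH2Cl2, 0 °C → rt; aq. HCl
Reagents that add atoms: none
Why: Friedel–Crafts acylation of the electron-rich triol at one of its two equivalent free carbons, and the acyl group deactivates the ring so that the reaction should stop after one acylation.

Step 2
Reactants: 3 1-(2,4,6-trihydroxy-3-methylphenyl)pentan-1-one
Product: 4 2,4,6-trihydroxy-3-methyl-5-pentanoylbenzaldehyde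
Conditions: POCl3, DMF, EtOAc, 0 °C → rt; then H2O, 50 °C
Reagents that add atoms: N,N-dimethylformamide CN(C)C=O; water O
Why: Vilsmeier–Haack formylation, in which the chloroiminium ion can only attack the single remaining ring CH, activated by three hydroxyls, and hydrolysis of the iminium salt gives the aldehyde.

Step 3
Reactants: 4 2,4,6-trihydroxy-3-methyl-5-pentanoylbenzaldehyde
Product: 5 2,4,6-tris(benzyloxy)-3-methyl-5-pentanoylbenzaldehyde
Conditions: BnBr (4 equiv), K2CO3, Bu4NI (cat.), DMF, 60 °C
Reagents that add atoms: benzyl bromide BrCc1ccccc1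
Why: Williamson etherification, in which the two carbonyl groups lower the carbon nucleophilicity of the phenoxides so that alkylation in a dipolar aprotic solvent should occur on oxygen, and warming overcomes the hydrogen bonds to the carbonyls.

Step 4
Reactants: 5 2,4,6-tris(benzyloxy)-3-methyl-5-pentanoylbenzaldehyde
Product: 6 1-[2,4,6-tris(benzyloxy)-3-(hydroxymethyl)-5-methylphenyl]pentan-1-one
Conditions: NaBH4, THF/MeOH, −10 → 0 °C
Reagents that add atoms: none
Why: Chemoselective borohydride reduction, the aldehyde reacting much faster than the aryl ketone, which is flanked by two benzyloxy groups and twisted out of the ring plane.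

Step 5
Reactants: 6 1-[2,4,6-tris(benzyloxy)-3-(hydroxymethyl)-5-methylphenyl]pentan-1-one
Product: 7 1-[2,4,6-tris(benzyloxy)-3-(bromomethyl)-5-methylphenyl]pentan-1-one
Conditions: CBr4, PPh3, CH2Cl2, 0 °C; used crude at once
Reagents that add atoms: carbon tetrabromide BrC(Br)(Br)Br
Why: Appel bromination of a primary benzylic alcohol under neutral conditions, which spares the benzyl ethers and the ketone; the electron-rich bromide is not stored.

Step 6
Reactants: 8 trichloroethylene
Product: 9 (E)-1,2-dichloro-1-methoxyethene
Conditions: KOMe, THF, −50 °C → rt; fractional distillation (or use as a titrated THF solution)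
Reagents that add atoms: potassium methoxide C[O-].[K+]
Why: Base-induced loss of HCl from trichloroethylene and anti addition of methoxide to the dichloroacetylene so formed, the first stage of the Greene alkynyl ether synthesis.

Step 7
Reactants: 7 1-[2,4,6-tris(benzyloxy)-3-(bromomethyl)-5-methylphenyl]pentan-1-one; 9 (E)-1,2-dichloro-1-methoxyethene
Product: 13 1-[2,4,6-tris(benzyloxy)-3-(3-methoxyprop-2-yn-1-yl)-5-methylphenyl]pentan-1-one, via chloro(methoxy)ethyne 10 (not isolated), via lithium methoxyacetylide 11 (not isolated), via methoxyethynylzinc chloride 12 (not isolated)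
Conditions: 9 (1.5 equiv), n-BuLi (2.0 equiv per 9), THF, −78 → −40 °C; ZnCl2, −78 → 0 °C; then 7, Pd(PPh3)4 (5 mol %), THF, 0 °C → rt; work-up at pH ≥ 7, silica deactivated with Et3N
Reagents that add atoms: none
Why: Negishi coupling of a benzylic bromide with an alkynylzinc halide, in which the zinc acetylide (from elimination, chlorine–lithium exchange and transmetalation) should not add to the hindered ketone and zerovalent palladium inserts readily into the benzylic C–Br bond.

Step 8
Reactants: 14 benzyl alcohol; 8 trichloroethylene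
Product: 18 1-(benzyloxy)prop-1-yne, via benzyl (E)-1,2-dichlorovinyl ether 15 (not isolated), via (benzyloxy)chloroethyne 16 (not isolated), via lithium (benzyloxy)acetylide 17 (not isolated)
Conditions: KH, THF, 0 °C → rt; 8, −50 °C → rt; n-BuLi (2.2 equiv), −78 → −40 °C; MeI, HMPA, −78 → 20 °C; isolation below 25 °C
Reagents that add atoms: iodomethane CI
Why: One-pot Greene synthesis of an alkynyl ether (alkoxide addition to dichloroacetylene, elimination and chlorine–lithium exchange, then C-methylation of the lithium alkoxyacetylide), run and worked up cold because benzyl alkynyl ethers undergo a [3,3] shift on warming.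

Step 9
Reactants: 18 1-(benzyloxy)prop-1-yne; 19 acetone
Product: 21 3-(benzyloxy)-2-methylcyclobut-2-en-1-one, via ketene 20 (not isolated)
Conditions: acetone vapour over a glowing wire (ketene lamp); ketene stream passed into 18, CH2Cl2, 0 °C → rt
Reagents that add atoms: none
Why: Thermal [2+2] cycloaddition of ketene with an electron-rich alkoxyalkyne, the nucleophilic methyl-bearing alkyne carbon bonding to the ketene carbonyl carbon, which puts methyl at C2 and benzyloxy at C3 of the cyclobutenone.

Step 10
Reactants: 13 1-[2,4,6-tris(benzyloxy)-3-(3-methoxyprop-2-yn-1-yl)-5-methylphenyl]pentan-1-one; 21 3-(benzyloxy)-2-methylcyclobut-2-en-1-one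
Product: 26 1-[2,4,6-tris(benzyloxy)-3-{[4-(benzyloxy)-6-hydroxy-2-methoxy-3-methylphenyl]methyl}-5-methylphenyl]pentan-1-one, via vinylketene 22 (not isolated), via vinylcyclobutenone 23 (not isolated), via dienylketene 24 (not isolated), via cyclohexadienone 25 (not isolated)
Conditions: 21 (2 equiv), degassed toluene, 120 °C, sealed tube; then KOH, MeOH, rt (frees any product phenol acylated by the vinylketene)
Reagents that add atoms: none
Why: Heating opens cyclobutenone 21 reversibly by a four-electron electrocyclic reaction to the (1-benzyloxyvinyl)ketene 22, which adds to ynol ether 13 in a [2+2] cycloaddition to give the 4-vinylcyclobutenone 23, and a second four-electron opening gives dienylketene 24. This is the Danheiser benzannulation of a cyclobutenone with an alkoxyalkyne, which is known to deliver resorcinol monoethers. Ring B is closed by six-electron electrocyclization of 24 (bond C2'–C3', between the ketene carbon and the vinyl CH2) to cyclohexa-2,4-dienone 25, which tautomerizes to the phenol, while the bonds C1'–C2' and C5'–C6' come from the [2+2] step. No stereocenter remains in 26, because the quaternary carbon of 23 forms as a racemate and becomes planar again on ring opening. The selectivity needed is the regiochemistry of the ketene–alkyne union, and the polarization of the ynol ether secures it: the alkyne carbon remote from oxygen, which bears the ring A benzyl group, is the nucleophile and bonds to the ketene carbonyl carbon, so the benzyl group ends up ortho and the methoxy group meta to the new hydroxyl. The methyl ynol ether has no β-hydrogen for retro-ene loss of an alkene, so it should survive the temperature needed to open the alkoxy-stabilized cyclobutenone, and because ring opening of 23 is reversible only the dienylketene geometry that can cyclize is drained.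

Step 11
Reactants: 26 1-[2,4,6-tris(benzyloxy)-3-{[4-(benzyloxy)-6-hydroxy-2-methoxy-3-methylphenyl]methyl}-5-methylphenyl]pentan-1-one
Product: 27 6-(benzyloxy)-2-hydroxy-4-methoxy-5-methyl-3-{[2,4,6-tris(benzyloxy)-3-methyl-5-pentanoylphenyl]methyl}benzaldehyde
Conditions: MgCl2, Et3N, (CH2O)n, MeCN, reflux; dilute aq. HCl work-up
Reagents that add atoms: paraformaldehyde (formaldehyde) C=O
Why: Magnesium-mediated ortho-formylation of a phenol (Casnati–Skattebøl), in which the magnesium phenoxide delivers formaldehyde to the only free ortho carbon C3' and a second formaldehyde oxidizes the hydroxymethyl stage to the aldehyde, with no Lewis acid strong enough to cleave benzyl ethers.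

Step 12
Reactants: 27 6-(benzyloxy)-2-hydroxy-4-methoxy-5-methyl-3-{[2,4,6-tris(benzyloxy)-3-methyl-5-pentanoylphenyl]methyl}benzaldehyde
Product: 28 1-[2,4,6-tris(benzyloxy)-3-{[4-(benzyloxy)-2-hydroxy-3-(1-hydroxybutyl)-6-methoxy-5-methylphenyl]methyl}-5-methylphenyl]pentan-1-one (racemic)
Conditions: n-PrMgBr (2.5 equiv), THF, −40 → 0 °C; aq. NH4Cl
Reagents that add atoms: propylmagnesium bromide CCC[Mg]Br
Why: Grignard addition to the aldehyde after deprotonation of the phenol, the shielded ring A ketone being expected to stay untouched at this temperature; the carbinol stereocenter forms as a racemate without control because the next step removes it.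

Step 13
Reactants: 28 1-[2,4,6-tris(benzyloxy)-3-{[4-(benzyloxy)-2-hydroxy-3-(1-hydroxybutyl)-6-methoxy-5-methylphenyl]methyl}-5-methylphenyl]pentan-1-one
Product: 29 1-[2,4,6-tris(benzyloxy)-3-{[4-(benzyloxy)-3-butanoyl-2-hydroxy-6-methoxy-5-methylphenyl]methyl}-5-methylphenyl]pentan-1-one
Conditions: activated MnO2 (excess), CH2Cl2, rt
Reagents that add atoms: none
Why: Manganese dioxide oxidation of a benzylic alcohol to the aryl ketone under neutral conditions, which avoids acid-promoted loss of water from the ortho-hydroxybenzyl alcohol and leaves the ethers intact; the stereocenter disappears.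

Step 14
Reactants: 29 1-[2,4,6-tris(benzyloxy)-3-{[4-(benzyloxy)-3-butanoyl-2-hydroxy-6-methoxy-5-methylphenyl]methyl}-5-methylphenyl]pentan-1-one
Product: 30 1-[3-[(3-butanoyl-2,4-dihydroxy-6-methoxy-5-methylphenyl)methyl]-2,4,6-trihydroxy-5-methylphenyl]pentan-1-one
Conditions: H2 (1 atm), Pd/C (10 %), EtOAc/MeOH, rt
Reagents that add atoms: none
Why: Hydrogenolysis of the four aryl benzyl ethers over palladium on carbon, to which the methyl ether, the two hydrogen-bonded aryl ketones and the diarylmethane bridge should be stable.

**Compound list**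
1 | 2-methylphloroglucinol (2-methylbenzene-1,3,5-triol) | Cc1c(O)cc(O)cc1O | starting material
2 | pentanoyl chloride | CCCCC(Cl)=O | starting material
3 | 1-(2,4,6-trihydroxy-3-methylphenyl)pentan-1-one | CCCCC(=O)c1c(O)cc(O)c(C)c1O | intermediate
4 | 2,4,6-trihydroxy-3-methyl-5-pentanoylbenzaldehyde | CCCCC(=O)c1c(O)c(C)c(O)c(C=O)c1O | intermediate
5 | 2,4,6-tris(benzyloxy)-3-methyl-5-pentanoylbenzaldehyde | CCCCC(=O)c1c(OCc2ccccc2)c(C)c(OCc2ccccc2)c(C=O)c1OCc1ccccc1 | intermediate
6 | 1-[2,4,6-tris(benzyloxy)-3-(hydroxymethyl)-5-methylphenyl]pentan-1-one | CCCCC(=O)c1c(OCc2ccccc2)c(C)c(OCc2ccccc2)c(CO)c1OCc1ccccc1 | intermediate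
7 | 1-[2,4,6-tris(benzyloxy)-3-(bromomethyl)-5-methylphenyl]pentan-1-one | CCCCC(=O)c1c(OCc2ccccc2)c(C)c(OCc2ccccc2)c(CBr)c1OCc1ccccc1 | intermediate
8 | trichloroethylene | ClC=C(Cl)Cl | starting material
9 | (E)-1,2-dichloro-1-methoxyethene | CO/C(Cl)=C\Cl | intermediate
10 | chloro(methoxy)ethyne | COC#CCl | intermediate (not isolated)
11 | lithium methoxyacetylide | [Li]C#COC | intermediate (not isolated)
12 | methoxyethynylzinc chloride | COC#C[Zn]Cl | intermediate (not isolated)
13 | 1-[2,4,6-tris(benzyloxy)-3-(3-methoxyprop-2-yn-1-yl)-5-methylphenyl]pentan-1-one | COC#CCc1c(OCc2ccccc2)c(C)c(OCc2ccccc2)c(C(=O)CCCC)c1OCc1ccccc1 | intermediate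
14 | benzyl alcohol | OCc1ccccc1 | starting material
15 | benzyl (E)-1,2-dichlorovinyl ether | Cl/C=C(/Cl)OCc1ccccc1 | intermediate (not isolated)
16 | (benzyloxy)chloroethyne | ClC#COCc1ccccc1 | intermediate (not isolated)
17 | lithium (benzyloxy)acetylide | [Li]C#COCc1ccccc1 | intermediate (not isolated)
18 | 1-(benzyloxy)prop-1-yne | CC#COCc1ccccc1 | intermediate
19 | acetone | CC(C)=O | starting material
20 | ketene | C=C=O | intermediate (not isolated)
21 | 3-(benzyloxy)-2-methylcyclobut-2-en-1-one | CC1=C(OCc2ccccc2)CC1=O | intermediate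
22 | 3-(benzyloxy)-2-methylbuta-1,3-dien-1-one (vinylketene) | O=C=C(C)C(=C)OCc1ccccc1 | intermediate (not isolated)
23 | 4-[1-(benzyloxy)ethenyl]-3-methoxy-4-methyl-2-{[2,4,6-tris(benzyloxy)-3-methyl-5-pentanoylphenyl]methyl}cyclobut-2-en-1-one (racemic) | COC1=C(Cc2c(OCc3ccccc3)c(C)c(OCc3ccccc3)c(C(=O)CCCC)c2OCc2ccccc2)C(=O)C1(C)C(=C)OCc1ccccc1 | intermediate (not isolated)
24 | (3E)-5-(benzyloxy)-3-methoxy-4-methyl-2-{[2,4,6-tris(benzyloxy)-3-methyl-5-pentanoylphenyl]methyl}hexa-1,3,5-trien-1-one (dienylketene) | O=C=C(Cc1c(OCc2ccccc2)c(C)c(OCc2ccccc2)c(C(=O)CCCC)c1OCc1ccccc1)/C(OC)=C(C)\C(=C)OCc1ccccc1 | intermediate (not isolated)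
25 | 5-(benzyloxy)-3-methoxy-4-methyl-2-{[2,4,6-tris(benzyloxy)-3-methyl-5-pentanoylphenyl]methyl}cyclohexa-2,4-dien-1-one | COC1=C(Cc2c(OCc3ccccc3)c(C)c(OCc3ccccc3)c(C(=O)CCCC)c2OCc2ccccc2)C(=O)CC(OCc2ccccc2)=C1C | intermediate (not isolated)
26 | 1-[2,4,6-tris(benzyloxy)-3-{[4-(benzyloxy)-6-hydroxy-2-methoxy-3-methylphenyl]methyl}-5-methylphenyl]pentan-1-one | COc1c(C)c(OCc2ccccc2)cc(O)c1Cc1c(OCc2ccccc2)c(C)c(OCc2ccccc2)c(C(=O)CCCC)c1OCc1ccccc1 | intermediate
27 | 6-(benzyloxy)-2-hydroxy-4-methoxy-5-methyl-3-{[2,4,6-tris(benzyloxy)-3-methyl-5-pentanoylphenyl]methyl}benzaldehyde | COc1c(C)c(OCc2ccccc2)c(C=O)c(O)c1Cc1c(OCc2ccccc2)c(C)c(OCc2ccccc2)c(C(=O)CCCC)c1OCc1ccccc1 | intermediate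
28 | 1-[2,4,6-tris(benzyloxy)-3-{[4-(benzyloxy)-2-hydroxy-3-(1-hydroxybutyl)-6-methoxy-5-methylphenyl]methyl}-5-methylphenyl]pentan-1-one (racemic) | COc1c(C)c(OCc2ccccc2)c(C(O)CCC)c(O)c1Cc1c(OCc2ccccc2)c(C)c(OCc2ccccc2)c(C(=O)CCCC)c1OCc1ccccc1 | intermediate
29 | 1-[2,4,6-tris(benzyloxy)-3-{[4-(benzyloxy)-3-butanoyl-2-hydroxy-6-methoxy-5-methylphenyl]methyl}-5-methylphenyl]pentan-1-one | COc1c(C)c(OCc2ccccc2)c(C(=O)CCC)c(O)c1Cc1c(OCc2ccccc2)c(C)c(OCc2ccccc2)c(C(=O)CCCC)c1OCc1ccccc1 | intermediate
30 | 1-[3-[(3-butanoyl-2,4-dihydroxy-6-methoxy-5-methylphenyl)methyl]-2,4,6-trihydroxy-5-methylphenyl]pentan-1-one | CCCCC(=O)c1c(O)c(C)c(O)c(Cc2c(O)c(C(=O)CCC)c(O)c(C)c2OC)c1O | target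

**Step count**
Total: 14 steps. Longest linear sequence: 11 steps (1, 2, 3, 4, 5, 7, 10, 11, 12, 13, 14).

**Steps most likely to fail**

Step 10. The alkoxy group at C3 stabilizes cyclobutenone 21, so its ring opening may be slow, and the bulky benzylic substituent of 13 may slow the [2+2] step; the vinylketene would then be consumed by dimerization or by acylating phenols, and conversion of 13 would stall. The fallback gives up the benzannulation and benzylates a preformed ring B; it sets out from 1 and from benzylic alcohol 6. Friedel–Crafts acylation of 1 with butanoyl chloride and AlCl3 should give 1-(2,4,6-trihydroxy-3-methylphenyl)butan-1-one F1. Methylation with one equivalent of Me2SO4 and K2CO3 in acetone should occur at the hydroxyl para to the ketone, the only one not hydrogen-bonded to it, to give 1-(2,6-dihydroxy-4-methoxy-3-methylphenyl)butan-1-one F2. Acid-catalysed Friedel–Crafts benzylation of F2 at its single free ring carbon with 6 (Sc(OTf)3 cat., CH2Cl2/MeNO2, rt) should give 1-[2,4,6-tris(benzyloxy)-3-[(3-butanoyl-2,4-dihydroxy-6-methoxy-5-methylphenyl)methyl]-5-methylphenyl]pentan-1-one F3. Hydrogenolysis under the conditions of step 14 comes back to the route at target 30.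

Step 7. The zinc acetylide may be lost by protonation or may transmetalate poorly, the electron-rich bromide 7 may ionize or homocouple, and the ynol ether may be hydrated during isolation. The fallback replaces the basic zinc reagent made in the flask by an isolated, neutral tin reagent; it sets out from 9 and 7. Treatment of 9 with n-BuLi (2 equiv) and then Bu3SnCl should give tributyl(methoxyethynyl)stannane F4, purified by distillation. Stille coupling of F4 with 7 (Pd(PPh3)4, toluene, 60 °C) comes back to the route at 13.

Step 8. Benzyl alkynyl ethers rearrange by a [3,3] shift on mild warming, and butyllithium may deprotonate the benzylic position and trigger a Wittig rearrangement, so 18 may be lost during alkylation or isolation. The fallback puts the benzyl group on after the four-membered ring is made; it sets out from acetone 19 and benzyl alcohol 14 and replaces steps 8 and 9. Ketene 20 from 19 is passed into commercial 1-ethoxyprop-1-yne F5 (CH2Cl2, 0 °C) to give 3-ethoxy-2-methylcyclobut-2-en-1-one F6. Acid-catalysed exchange of this vinylogous ester with 14 (TsOH cat., toluene, 40 °C, reduced pressure to remove ethanol) comes back to the route at 21.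

**Further compounds**
F1 | step 10 | 1-(2,4,6-trihydroxy-3-methylphenyl)butan-1-one | CCCC(=O)c1c(O)cc(O)c(C)c1O
F2 | step 10 | 1-(2,6-dihydroxy-4-methoxy-3-methylphenyl)butan-1-one | CCCC(=O)c1c(O)cc(OC)c(C)c1O
F3 | step 10 | 1-[2,4,6-tris(benzyloxy)-3-[(3-butanoyl-2,4-dihydroxy-6-methoxy-5-methylphenyl)methyl]-5-methylphenyl]pentan-1-one | COc1c(C)c(O)c(C(=O)CCC)c(O)c1Cc1c(OCc2ccccc2)c(C)c(OCc2ccccc2)c(C(=O)CCCC)c1OCc1ccccc1
F4 | step 7 | tributyl(methoxyethynyl)stannane | CCCC[Sn](CCCC)(CCCC)C#COC
F5 | step 8 | 1-ethoxyprop-1-yne | CCOC#CC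
F6 | step 8 | 3-ethoxy-2-methylcyclobut-2-en-1-one | CCOC1=C(C)C(=O)C1
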